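**Plan**

1. Locants: lactam N4–C9a(=O)–C1–C2–C3; large ring N4–C5–C6–C7–C8–C9(=O)–C10(Et)–C11–C12–C1–C9a; lactone B = O–C11–C12–C13(Me)–C14(=O); lactone D = C18(on C3)–C19–C20(Me)–C21(=O)–O. Cuts, in order: C7=C8 unsaturation put back; ring bond C5–C6 (last C–C bond, by CO2-extrusive ring contraction of a 13-membered lactone in which a carboxyl on C5 is esterified to O–C6); that ester C–O bond; N4–C5 (carbene N–H insertion); C10–C11 and C11–O of lactone B (aldol, lactonisation); C1–C12 and C13–CH3 (tandem Michael addition/alkylation); C18–C19 (acyl–alkylzinc coupling).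
2. Feature that makes the key event possible: C5 is the N–CH2 of lactam N4, so with a carboxyl it is a glycine α-carbon that becomes an α-amido radical on loss of CO2. C6 is γ to the C9 ketone, so C6–C7–C8 is an acyl-substituted allyl unit. An ester between the two gives a 13-membered lactone that is far easier to close than the 11-membered carbocycle, and ionisation plus decarboxylation turns it into the 11-membered keto-lactam ring.
3. Forward order of rings: lactam (from the pool) → lactone D (step 3) → menthyl acetal lactone as a temporary ring (step 6, opened in step 7) → lactone B (step 9) → 13-membered lactone (step 12) → 11-membered ring (step 13) → saturation (step 14).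
4. Stereochemistry: C3 from L-pyroglutamic acid; C20 from bromo ester 3; C18 by Felkin–Anh reduction; C1 by enolate attack anti to the C3 substituent; C12 and C13 from the (5S)-menthyloxy acetal template; C10 and C11 by a reagent-controlled syn boron aldol.
5. From the aldol onward C10–H is α to the C9 ketone and β to the C11 acyloxy group, so every later step is neutral, acidic or photochemical.

Key step: step 13

Assumption: (−)-Ipc2BOTf is taken to be the antipode that sends the (Z)-enolate to the aldehyde face giving 10S,11R; if a model aldol shows the opposite sense, (+)-Ipc2BOTf is used with no other change.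

**Route**

Step 1
Reactants: 1 L-pyroglutamic acid
Product: 2 S-ethyl (2S)-5-oxopyrrolidine-2-carbothioate
Conditions: EtSH, DCC, DMAP (cat.), CH2Cl2/DMF, 0 °C to rt
Reagents that add atoms: ethanethiol, CCS
Why: Steglich-type carbodiimide thioesterification activates the acid as the thioester needed for the ketone synthesis without touching the C3 stereocentre taken from the amino acid pool.

Step 2
Reactants: 2 S-ethyl (2S)-5-oxopyrrolidine-2-carbothioate; 3 methyl (2R)-3-bromo-2-methylpropanoate
Product: 5 methyl (2S)-2-methyl-4-oxo-4-[(2S)-5-oxopyrrolidin-2-yl]butanoate, via alkylzinc bromide 4 (not isolated)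
Conditions: 3, Zn dust, LiCl, THF, 40 °C; then 2, PdCl2(PPh3)2 (5 mol %), toluene/THF, rt
Reagents that add atoms: none
Why: Fukuyama coupling (palladium-catalysed acylation of an alkylzinc halide by a thioester) stops at the ketone and tolerates the ester and the lactam N–H, and C20 is carried unchanged from 3 because the zinc-bearing carbon is not the stereocentre.

Step 3
Reactants: 5 methyl (2S)-2-methyl-4-oxo-4-[(2S)-5-oxopyrrolidin-2-yl]butanoate
Product: 7 (5S)-5-[(2S,4S)-4-methyl-5-oxooxolan-2-yl]pyrrolidin-2-one, via hydroxy ester 6 (not isolated)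
Conditions: LiBH(s-Bu)3, THF, −78 to 0 °C; aqueous work-up
Reagents that add atoms: none
Why: Felkin–Anh reduction (polar model, the amide-type N4 does not chelate) by the bulky hydride should set 18S with the hydroxyl syn to N4, and the alkoxide closes lactone D on the methyl ester by lactonisation.

Step 4
Reactants: 7 (5S)-5-[(2S,4S)-4-methyl-5-oxooxolan-2-yl]pyrrolidin-2-one
Product: 8 tert-butyl (2S)-2-[(2S,4S)-4-methyl-5-oxooxolan-2-yl]-5-oxopyrrolidine-1-carboxylate
Conditions: Boc2O, DMAP (cat.), Et3N, MeCN, rt
Reagents that add atoms: di-tert-butyl dicarbonate, CC(C)(C)OC(=O)OC(=O)OC(C)(C)C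
Why: N-acylation with Boc2O under DMAP catalysis turns the lactam into an imide-type carbamate whose C1–H2 is the most acidic and least hindered C–H of the molecule, as the next step needs.

Step 5
Reactants: 9 5-hydroxyfuran-2(5H)-one; 10 (+)-menthol
Product: 11 (5S)-5-{[(1S,2R,5S)-5-methyl-2-(propan-2-yl)cyclohexyl]oxy}furan-2(5H)-one
Conditions: camphorsulfonic acid (cat.), toluene, reflux, Dean–Stark; crystallisation with acid epimerisation of the mother liquor
Reagents that add atoms: none
Why: Acid-catalysed acetalisation of the lactol, in which the acetal carbon epimerises under the acid while the (5S) epimer of the (+)-menthyl series crystallises, so the material should funnel into 11 (crystallisation-induced diastereomer transformation).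

Step 6
Reactants: 8 tert-butyl (2S)-2-[(2S,4S)-4-methyl-5-oxooxolan-2-yl]-5-oxopyrrolidine-1-carboxylate; 11 (5S)-5-(d-menthyloxy)furan-2(5H)-one
Product: 14 N-Boc lactam carrying at C1 the (11S,12S,13S)-11-(d-menthyloxy)-13-methyl-14-oxo lactone (1S,3S,18S,20S), via lithium lactam enolate 12 (not isolated), via lithium lactone enolate 13 (not isolated)
Conditions: LiN(SiMe3)2, THF, −78 °C; 11, −78 °C; then MeI, DMPU, −78 to −40 °C
Reagents that add atoms: iodomethane, CI
Why: Tandem Michael addition–enolate alkylation on a 5-alkoxybutenolide, in which the lactam enolate reacts on the face anti to the C3 substituent (C1, 1,3-trans), the butenolide on the face anti to the menthyloxy group (C12), and iodomethane enters anti to the new C12 substituent (C13).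

Step 7
Reactants: 14 N-Boc menthyl acetal adduct
Product: 16 methyl (2S,3S)-3-formyl-2-methyl-3-{(3S,5S)-5-[(2S,4S)-4-methyl-5-oxooxolan-2-yl]-2-oxopyrrolidin-3-yl}propanoate, via lactol 15 (not isolated)
Conditions: TFA/H2O (9:1), 40 °C; evaporate; then Me3SiCHN2 (1.1 equiv), PhMe/MeOH, 0 °C
Reagents that add atoms: water, O; (trimethylsilyl)diazomethane, C[Si](C)(C)C=[N+]=[N-]
Why: Acidolysis of the carbamate and acid hydrolysis of the acetal free the N4–H lactam and the lactol, and the diazoalkane then methylates only the carboxylic acid of the ring-opened tautomer (neutral esterification), which should funnel the ring–chain equilibrium into the open aldehyde ester without touching C12.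

Step 8
Reactants: 17 hex-1-en-3-one; 18 tert-butyldimethyl(prop-2-en-1-yloxy)silane
Product: 19 (E)-1-[(tert-butyldimethylsilyl)oxy]hept-2-en-4-one
Conditions: second-generation Grubbs catalyst (3 mol %), 18 in excess, CH2Cl2, 40 °C
Reagents that add atoms: none
Why: Olefin cross-metathesis between an enone that does not homodimerise and an allyl ether used in excess should give the (E)-enone under thermodynamic control.

Step 9
Reactants: 16 aldehyde methyl ester; 19 (E)-1-[(tert-butyldimethylsilyl)oxy]hept-2-en-4-one
Product: 22 N4–H lactam bis-lactone (lactones B and D closed) carrying at C10 the (E)-C9(=O)–C8=C7–C6H2–OTBS enone chain (1S,3S,10S,11R,12S,13S,18S,20S), via boron enolate 20 (not isolated), via hydroxy ester 21 (not isolated)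
Conditions: 19, (−)-Ipc2BOTf, i-Pr2NEt, CH2Cl2, −78 °C; 16, −78 to −20 °C; H2O2, MeOH/pH 7 buffer, 0 °C; then PPTS, CH2Cl2, rt
Reagents that add atoms: none
Why: Boron aldol addition in which the (Z)-enolate reacts through a chair Zimmerman–Traxler transition state to give the 10,11-syn adduct, the isopinocampheyl ligands select the aldehyde face (reagent control, 10S,11R), and acid closes lactone B on the C14 ester with retention at C11, cis to the C12 substituent.

Step 10
Reactants: 22 N4–H lactam bis-lactone silyloxy enone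
Product: 23 N4-(tert-butoxycarbonylmethyl) derivative of 22
Conditions: t-BuO2CCHN2 (slow addition), Rh2(OAc)4 (2 mol %), CH2Cl2, 40 °C
Reagents that add atoms: tert-butyl diazoacetate, CC(C)(C)OC(=O)C=[N+]=[N-]
Why: Rhodium-carbenoid N–H insertion alkylates the lactam nitrogen (forming N4–C5) at neutral pH, which spares the base-sensitive β-acyloxy ketone and both lactones.

Step 11
Reactants: 23 N4-(tert-butoxycarbonylmethyl) silyloxy enone
Product: 24 seco acid: N4–CH2CO2H and free C6–OH on the (E)-enone
Conditions: TFA/CH2Cl2 (1:3), 0 °C to rt; then THF/H2O, rt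
Reagents that add atoms: none
Why: Acidolysis of the tert-butyl ester (loss of isobutene) and acid-promoted cleavage of the primary silyl ether give the hydroxy acid without any base.

Step 12
Reactants: 24 seco acid
Product: 25 13-membered lactone (ring N4, C5, ester C(=O)–O, C6, C7=C8, C9–C12, C1, C9a)
Conditions: PPh3, DIAD, toluene/THF, slow addition of 24 (final 1 mM), 0 °C to rt
Reagents that add atoms: none
Why: Mitsunobu macrolactonisation activates the primary allylic C6–OH as an alkoxyphosphonium ion that the C5 carboxylate displaces under neutral conditions, and an SN2 or an SN2' ester would feed the same allyl cation in step 13.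

Step 13
Reactants: 25 13-membered allyl glycinate lactone
Product: 26 11-membered keto-lactam with (E)-C7=C8 enone (7,8-didehydro target)
Conditions: Pd(PPh3)4 (10 mol %), Ir[dF(CF3)ppy]2(dtbbpy)PF6 (2 mol %), degassed MeCN (2 mM), blue LEDs (450 nm), 25 °C, no base
Reagents that add atoms: none
Why: Proposed new method: zerovalent palladium ionises the allylic C6–O ester bond of 25 (a γ-acyloxy enone, O=C9–C8=C7–C6) to a zwitterion holding a C8-acyl π-allyl palladium cation and the N4–C5H2–CO2 carboxylate; the excited trivalent iridium photocatalyst oxidises the carboxylate, CO2 is lost, the α-amido radical at C5 is captured at C6 of the allyl–palladium unit (capture at palladium then reductive elimination, or direct attack on the allyl ligand), and the reduced divalent iridium returns palladium to the zerovalent state. The closest known reaction type is the dual photoredox/palladium decarboxylative allylation of N-acyl α-amino acid allyl esters, which forms the same α-amido C–allyl bond from an acyclic ester; here the ester is the 13-membered lactone, so the event becomes a CO2-extrusive ring contraction. The only ring closed is the 11-membered carbocycle (N4, C5 to C12, C1, C9a), closed in the endo sense at the distal terminus C6 of the C6–C7–C8 allyl unit so that C7=C8 stays in the ring as the enone, while the γ-lactam and lactone B are spectators. No stereocentre is created (C5 and C6 become CH2) and none is touched, because no base is present and C10–H is never enolised. The step needs attack at C6 rather than C8 (which would give a nine-membered ring), secured by the C9 acyl group that keeps conjugation and by the lower strain of the larger ring; it needs oxidation of the carboxylate only, secured because the lactam nitrogen lone pair is amide-bound; and it needs ring closure over oligomerisation, secured by 2 mM dilution and by both reacting ends arising from one ester bond of one molecule.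

Step 14
Reactants: 26 11-membered keto-lactam enone
Product: 27 target CNP0147860.1
Conditions: H2 (1 atm), Pd/C (10%), EtOAc, rt
Reagents that add atoms: none
Why: Heterogeneous catalytic hydrogenation saturates the conjugated disubstituted C7=C8 bond at neutral pH and creates no stereocentre, leaving ketone, lactam and both lactones untouched.

**Compound list**

1 | L-pyroglutamic acid, (2S)-5-oxopyrrolidine-2-carboxylic acid | N1C(=O)CC[C@H]1C(=O)O | starting material
2 | S-ethyl (2S)-5-oxopyrrolidine-2-carbothioate | N1C(=O)CC[C@H]1C(=O)SCC | intermediate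
3 | methyl (2R)-3-bromo-2-methylpropanoate | BrC[C@H](C)C(=O)OC | starting material
4 | [(2R)-3-methoxy-2-methyl-3-oxopropyl]zinc bromide | Br[Zn]C[C@H](C)C(=O)OC | intermediate
5 | methyl (2S)-2-methyl-4-oxo-4-[(2S)-5-oxopyrrolidin-2-yl]butanoate | N1C(=O)CC[C@H]1C(=O)C[C@H](C)C(=O)OC | intermediate
6 | methyl (2S,4S)-4-hydroxy-2-methyl-4-[(2S)-5-oxopyrrolidin-2-yl]butanoate | N1C(=O)CC[C@H]1[C@@H](O)C[C@H](C)C(=O)OC | intermediate
7 | (5S)-5-[(2S,4S)-4-methyl-5-oxooxolan-2-yl]pyrrolidin-2-one | N1C(=O)CC[C@H]1[C@@H]1C[C@H](C)C(=O)O1 | intermediate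
8 | tert-butyl (2S)-2-[(2S,4S)-4-methyl-5-oxooxolan-2-yl]-5-oxopyrrolidine-1-carboxylate | CC(C)(C)OC(=O)N1C(=O)CC[C@H]1[C@@H]1C[C@H](C)C(=O)O1 | intermediate
9 | 5-hydroxyfuran-2(5H)-one (racemic lactol) | OC1OC(=O)C=C1 | starting material
10 | (+)-menthol, (1S,2R,5S)-5-methyl-2-(propan-2-yl)cyclohexan-1-ol | O[C@H]1C[C@@H](C)CC[C@@H]1C(C)C | starting material
11 | (5S)-5-{[(1S,2R,5S)-5-methyl-2-(propan-2-yl)cyclohexyl]oxy}furan-2(5H)-one | O=C1C=C[C@@H](O[C@H]2C[C@@H](C)CC[C@@H]2C(C)C)O1 | intermediate
12 | lithium enolate of 8 (O-lithio, C1=C9a) | CC(C)(C)OC(=O)N1C(O[Li])=CC[C@H]1[C@@H]1C[C@H](C)C(=O)O1 | intermediate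
13 | lithium lactone enolate from Michael addition of 12 to 11 (C13=C14–OLi) | CC(C)(C)OC(=O)N1C(=O)[C@@H](C[C@H]1[C@@H]1C[C@H](C)C(=O)O1)[C@@H]1[C@@H](O[C@H]2C[C@@H](C)CC[C@@H]2C(C)C)OC(O[Li])=C1 | intermediate
14 | N-Boc lactam with C1-bound (11S,12S,13S)-menthyloxy methyl lactone | CC(C)(C)OC(=O)N1C(=O)[C@@H](C[C@H]1[C@@H]1C[C@H](C)C(=O)O1)[C@@H]1[C@@H](O[C@H]2C[C@@H](C)CC[C@@H]2C(C)C)OC(=O)[C@H]1C | intermediate
15 | N4–H lactam lactol (C11 hemiacetal, both anomers, in equilibrium with the aldehyde acid) | N1C(=O)[C@@H](C[C@H]1[C@@H]1C[C@H](C)C(=O)O1)[C@@H]1C(O)OC(=O)[C@H]1C | intermediate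
16 | methyl (2S,3S)-3-formyl-2-methyl-3-{(3S,5S)-5-[(2S,4S)-4-methyl-5-oxooxolan-2-yl]-2-oxopyrrolidin-3-yl}propanoate | N1C(=O)[C@@H](C[C@H]1[C@@H]1C[C@H](C)C(=O)O1)[C@H](C=O)[C@H](C)C(=O)OC | intermediate
17 | hex-1-en-3-one | CCCC(=O)C=C | starting material
18 | tert-butyldimethyl(prop-2-en-1-yloxy)silane | C=CCO[Si](C)(C)C(C)(C)C | starting material
19 | (E)-1-[(tert-butyldimethylsilyl)oxy]hept-2-en-4-one | CCCC(=O)/C=C/CO[Si](C)(C)C(C)(C)C | intermediate
20 | (Z)-diisopinocampheylboron enolate of 19 (C9–O–B, C9=C10) | CC/C=C(\OB([C@@H]1C[C@@H]2C[C@H]([C@H]1C)C2(C)C)[C@@H]1C[C@@H]2C[C@H]([C@H]1C)C2(C)C)/C=C/CO[Si](C)(C)C(C)(C)C | intermediate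
21 | syn-aldol hydroxy ester (10S,11R; C14 methyl ester still open) | N1C(=O)[C@@H](C[C@H]1[C@@H]1C[C@H](C)C(=O)O1)[C@@H]([C@H](C)C(=O)OC)[C@@H](O)[C@H](CC)C(=O)/C=C/CO[Si](C)(C)C(C)(C)C | intermediate
22 | N4–H lactam bis-lactone with (E)-silyloxy enone chain | N1C(=O)[C@@H](C[C@H]1[C@@H]1C[C@H](C)C(=O)O1)[C@@H]1[C@@H](OC(=O)[C@H]1C)[C@H](CC)C(=O)/C=C/CO[Si](C)(C)C(C)(C)C | intermediate
23 | N4-(tert-butoxycarbonylmethyl) derivative of 22 | CC(C)(C)OC(=O)CN1C(=O)[C@@H](C[C@H]1[C@@H]1C[C@H](C)C(=O)O1)[C@@H]1[C@@H](OC(=O)[C@H]1C)[C@H](CC)C(=O)/C=C/CO[Si](C)(C)C(C)(C)C | intermediate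
24 | seco acid (N4–CH2CO2H, C6–OH) | OC(=O)CN1C(=O)[C@@H](C[C@H]1[C@@H]1C[C@H](C)C(=O)O1)[C@@H]1[C@@H](OC(=O)[C@H]1C)[C@H](CC)C(=O)/C=C/CO | intermediate
25 | 13-membered allyl glycinate lactone | CC[C@@H]1C(=O)/C=C/COC(=O)CN2C(=O)[C@@H](C[C@H]2[C@@H]2C[C@H](C)C(=O)O2)[C@@H]2[C@H]1OC(=O)[C@H]2C | intermediate
26 | 11-membered keto-lactam with (E)-C7=C8 | CC[C@@H]1C(=O)/C=C/CCN2C(=O)[C@@H](C[C@H]2[C@@H]2C[C@H](C)C(=O)O2)[C@@H]2[C@H]1OC(=O)[C@H]2C | intermediate
27 | target CNP0147860.1 (1S,3S,10S,11R,12S,13S,18S,20S) | CC[C@@H]1C(=O)CCCCN2C(=O)[C@@H](C[C@H]2[C@@H]2C[C@H](C)C(=O)O2)[C@@H]2[C@H]1OC(=O)[C@H]2C | target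

**Totals and risks**

Total step count: 14. Longest linear sequence: 12 steps (steps 1–4, 6, 7, 9–14); steps 5 and 8 are side branches.

Steps most likely to fail:

1. Step 13 (Proposed new method). What may go wrong: reduction or protonation of the C5 radical before C–C bond formation (loss of CO2 without ring closure), coupling at C8 instead of C6, or oligomerisation. Fallback with known chemistry, a two-electron Tsuji–Trost macrocyclisation of a soft aminomalonate carbon nucleophile, sets out from 22. Rh2(OAc)4-catalysed N–H insertion of dibenzyl diazomalonate should give the N4-aminomalonate F1. HF·pyridine removes the silyl ether to give the allylic alcohol F2, and methyl chloroformate/pyridine gives the allylic methyl carbonate F3. Pd2(dba)3/dppe in THF at 3 mM should then close the 11-membered ring by attack of the malonate carbon on C6 of the acyl-substituted π-allyl palladium intermediate, giving the macrocyclic enone diester F4; closure of an 11-membered carbocycle by intramolecular palladium allylic alkylation of a stabilised carbanion is precedented in terpene synthesis. H2 over Pd/C cleaves both benzyl esters and saturates C7=C8 to give the malonic acid F5, which loses CO2 on gentle warming to give the C5 carboxylic acid F6. Photoredox hydrodecarboxylation (9-mesityl-10-methylacridinium tetrafluoroborate, (PhS)2, 2,6-lutidine, blue LEDs) or a Barton decarboxylation removes the last carboxyl, and the route is rejoined at 27.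

2. Step 9. What may go wrong: poor aldehyde-face selectivity when the chiral boron reagent and the C12 stereocentre are mismatched, or retro-aldol and oxa-Michael closure of the β-hydroxy enone during work-up. The fallback replaces reagent control by auxiliary control and sets out from 16. An Evans syn-aldol with the dibutylboron enolate (Bu2BOTf, i-Pr2NEt) of commercial (S)-4-benzyl-3-butanoyl-1,3-oxazolidin-2-one should give the syn-aldol imide F7. LiSEt (EtSH, n-BuLi, THF, 0 °C) displaces the auxiliary from the free β-hydroxy imide, and PPTS closes lactone B to give the thioester lactone F8. A base-free Liebeskind–Srogl coupling (Pd2(dba)3, tri(2-furyl)phosphine, copper thiophene-2-carboxylate CuO2CC4H3S) with (E)-[3-(tert-butyldimethylsilyloxy)prop-1-en-1-yl]boronic acid then installs the enone and rejoins the route at 22.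

3. Step 6. What may go wrong: proton transfer from the more acidic N-Boc lactam C1–H to the lactone enolate before methylation (methylation or epimerisation at C1), and incomplete facial control in the alkylation. The fallback carries the methyl group in the acceptor instead of alkylating, and sets out from 8. The enolate 12 is added to the methylated acceptor (5S)-5-(d-menthyloxy)-3-methylfuran-2(5H)-one F9, made as in step 5 from 5-hydroxy-3-methylfuran-2(5H)-one and 10. Kinetic protonation of the lactone enolate anti to the C12 substituent should give the 13-epimeric adduct F10, and catalytic DBU then equilibrates C13 to the more stable trans,trans lactone, rejoining the route at 14.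

Further compounds
F1 | step 13 | N4-[bis(benzyloxycarbonyl)methyl] derivative of 22 | O=C(OCc1ccccc1)C(C(=O)OCc1ccccc1)N1C(=O)[C@@H](C[C@H]1[C@@H]1C[C@H](C)C(=O)O1)[C@@H]1[C@@H](OC(=O)[C@H]1C)[C@H](CC)C(=O)/C=C/CO[Si](C)(C)C(C)(C)C
F2 | step 13 | allylic alcohol from F1 (C6–OH) | O=C(OCc1ccccc1)C(C(=O)OCc1ccccc1)N1C(=O)[C@@H](C[C@H]1[C@@H]1C[C@H](C)C(=O)O1)[C@@H]1[C@@H](OC(=O)[C@H]1C)[C@H](CC)C(=O)/C=C/CO
F3 | step 13 | allylic methyl carbonate from F2 | O=C(OCc1ccccc1)C(C(=O)OCc1ccccc1)N1C(=O)[C@@H](C[C@H]1[C@@H]1C[C@H](C)C(=O)O1)[C@@H]1[C@@H](OC(=O)[C@H]1C)[C@H](CC)C(=O)/C=C/COC(=O)OC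
F4 | step 13 | 11-membered enone with C5(CO2Bn)2 | CC[C@@H]1C(=O)/C=C/CC(C(=O)OCc3ccccc3)(C(=O)OCc3ccccc3)N2C(=O)[C@@H](C[C@H]2[C@@H]2C[C@H](C)C(=O)O2)[C@@H]2[C@H]1OC(=O)[C@H]2C
F5 | step 13 | saturated 11-membered ring with C5(CO2H)2 | CC[C@@H]1C(=O)CCCC(C(=O)O)(C(=O)O)N2C(=O)[C@@H](C[C@H]2[C@@H]2C[C@H](C)C(=O)O2)[C@@H]2[C@H]1OC(=O)[C@H]2C
F6 | step 13 | saturated 11-membered ring with C5–CO2H (both C5 epimers) | CC[C@@H]1C(=O)CCCC(C(=O)O)N2C(=O)[C@@H](C[C@H]2[C@@H]2C[C@H](C)C(=O)O2)[C@@H]2[C@H]1OC(=O)[C@H]2C
F7 | step 9 | Evans syn-aldol imide (10S,11R) of 16 | N1C(=O)[C@@H](C[C@H]1[C@@H]1C[C@H](C)C(=O)O1)[C@@H]([C@H](C)C(=O)OC)[C@@H](O)[C@H](CC)C(=O)N1C(=O)OC[C@@H]1Cc1ccccc1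
F8 | step 9 | lactone B S-ethyl thioester (C9 thioester) | N1C(=O)[C@@H](C[C@H]1[C@@H]1C[C@H](C)C(=O)O1)[C@@H]1[C@@H](OC(=O)[C@H]1C)[C@H](CC)C(=O)SCC
F9 | step 6 | (5S)-5-(d-menthyloxy)-3-methylfuran-2(5H)-one | CC1=C[C@@H](O[C@H]2C[C@@H](C)CC[C@@H]2C(C)C)OC1=O
F10 | step 6 | 13-epimer of 14 | CC(C)(C)OC(=O)N1C(=O)[C@@H](C[C@H]1[C@@H]1C[C@H](C)C(=O)O1)[C@@H]1[C@@H](O[C@H]2C[C@@H](C)CC[C@@H]2C(C)C)OC(=O)[C@@H]1C
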